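# Total synthesis proposal for (S)-N-{2-[6-(3,4-dimethoxyphenyl)-5,6,7,8-tetrahydroquinolin-6-yl]ethyl}-N-methylformamide (14)

Quinoline numbering is used throughout: N1, C2, C3, C4, C4a, C5, C6, C7, C8, C8a. The side chain on C6 is Cα–Cβ–N.

## Analysis of the target

1. Target 14 is a 5,6,7,8-tetrahydroquinoline. A pyridine ring (N1, C2, C3, C4, C4a, C8a; C2–C4 unsubstituted) is fused along C4a–C8a to a carbocycle (C4a, C5, C6, C7, C8, C8a).
2. The only stereocentre is the all-carbon quaternary C6, of (S) configuration. It carries a 3,4-dimethoxyphenyl group, the chain CαH2–CβH2–N(CH3)CHO, and the ring methylenes C5 and C7.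
3. C6 is stereogenic only because the two ring paths differ in length. C5 reaches the pyridine at C4a after one CH2, whereas C7–C8 reaches it at C8a after two. No heteroatom or carbonyl group sits next to C6 to steer a reagent.
4. The feature used here is that two of the four substituents on C6 are the same arm in disguise. C7–C8–C8a=N1 and Cα–Cβ–N–CH3 each consist of CH2CH2 plus one carbon and one nitrogen, so each is a 2-cyanoethyl group. In the first arm the nitrile has been consumed by a pyridine synthesis. In the second arm C and N have changed places.
5. C6 therefore hides a mirror plane. The rest of the pyridine (C4a=C4 and C3=C2) corresponds to two alkyne units.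
6. The sensitive groups are:
   - the tertiary formamide (hydride, strong base, hot acid);
   - the veratryl ring (oxidants and electrophiles, and ready 1,2-migration to any cationic centre at C5 or C7);
   - the basic pyridine nitrogen (alkylating agents, binding to metals).
7. The difficulty lies in making a benzylic quaternary centre enantioselectively without a neighbouring handle, and in fusing the pyridine in the correct orientation to it. These are one problem, because the position of the pyridine defines the configuration.

## Retrosynthetic reasoning

**14 to 13 (N–CHO).** The formyl group is cut first, and so is put on last. It would survive neither the hydride step nor a basic step. Acylation of the secondary amine 13 is selective over the pyridine nitrogen.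

**13 to 12, 10 and 9 (N–CH3 and Cβ–N).**
- The N-methyl carbon is traced to the carbamate carbonyl of 12, and that to the isocyanate 11.
- A Hofmann rearrangement connects 11 to the amide 10, which comes from the nitrile 9.
- In the forward direction Cβ migrates from carbon to nitrogen. All atoms of the cyanoethyl arm are kept: its nitrogen becomes the side-chain nitrogen and its carbon becomes N–CH3.
- The gain is that the side chain of 9 is identical in constitution with the arm that built C7–C8–C8a=N1.

**9 to 6 and 7 (key step).**
- Three bonds are cut: N1–C2, C3–C4 and C4a–C8a. Both rings open at once to the acyclic, achiral dinitrile-alkyne 6 and the silylalkyne 7, which supplies C2–C3.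
- No other cut removes both rings and the stereocentre together.
- The forward reaction must join the propargyl alkyne of 6, the alkyne 7 and one of the two enantiotopic nitriles of 6 in a [2+2+2] mode, and it must choose that nitrile under control of a chiral catalyst.

**6 to 5 and 3 (C4a≡C4, then C5).** The terminal alkyne comes from the aldehyde 5 by one-carbon homologation. Aldehyde 5 comes from the non-enolisable aldehyde 3 by a second one-carbon homologation. The formyl carbon of 3 becomes C5.

**3 to 1 and 2 (C6–C7 and C6–Cα).** Both bonds are made by the same reaction, a double conjugate addition of the benzylic carbon of 1 to 2. The quaternary carbon is formed without any stereochemical demand because the two new arms are identical.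

## Alternatives that were turned down

**Alternative 1: pyridine annulation on a preformed cyclohexenone (the textbook route).**
- Disconnection: C4–C4a and N1–C8a, which removes a C3N unit from the enantioenriched cyclohexenone A1.
- Forward key step: the α′-enolate of A1 (its only enolisable side) attacks a vinamidinium-type C3 electrophile. An ammonia source closes the ring to the dihydroquinoline A2, and C7=C8 is then hydrogenated.
- Reasons for rejection:
  - The annulation builds only the easy ring and sets no stereocentre, so the whole difficulty moves into A1.
  - The quaternary carbon of A1 needs its own asymmetric C–C bond formation and its own ring closure.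
  - The configuration of A1 is held only by the position of one C=C. Over-reduction or enone transposition would erase it.
  - The nitrogen must stay acylated throughout, because a free NHMe group adds to the enone β-carbon.
  - Quaternary carbon, carbocycle, stereocentre, pyridine and alkene removal become five separate tasks, which makes the sequence longer.

**Alternative 2: functionalisation of the intact bicycle.**
- Disconnection: C6–aryl and C6–Cα, starting from the ketone A3.
- Forward key step: palladium-catalysed α-arylation gives A4. Enantioselective alkylation of its enolate with a cyanomethyl halide under chiral phase-transfer control gives A5. The C5 carbonyl is then removed and the nitrile elaborated.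
- Reasons for rejection:
  - The C5 carbonyl serves only as a handle and is the hardest group to remove. It is neopentyl and conjugated to an electron-poor ring.
  - Any ionic deoxygenation passes through cationic character at C5, next to C6 with its veratryl group. This invites a 1,2-aryl shift through a phenonium ion, which would destroy the stereocentre.
  - Hydrazone- or thioketal-based methods must first add to a strongly hindered ketone, under conditions that also attack the nitrile.
  - The risk is spread over arylation, alkylation and deoxygenation rather than held in one step.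

**Alternative 3: strain-release ring expansion.**
- Disconnection: C4a–C5, with expansion of a four-membered ring, starting from the prochiral cyclobutanol A6.
- Forward key step: palladium(0) with a chiral ligand inserts into the C–Br bond. The alkoxide binds, one of the two enantiotopic ring C–C bonds breaks by β-carbon elimination, and C(sp2)–C(sp3) reductive elimination gives the ketone A7.
- Reasons for rejection:
  - After β-carbon elimination the metal sits on C5, in a 1,4-relation to an ortho C–H of the veratryl ring. A 1,4-metal shift through a five-membered metallacycle would compete with closure of the larger palladacycle.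
  - The product carries a superfluous C8 carbonyl.
  - The cyclobutanone precursor needs an alkene synthesis, a ketene [2+2] cycloaddition, dehalogenation and nitrogen protection. The way to A6 costs more than the key step wins.

Key step: step 4

Assumption: the sense of induction of the chiral cobalt catalyst in step 4 cannot be derived a priori; the ligand antipode that gives (R)-9 is used (both antipodes are accessible from the enantiomeric amino alcohols), and the configuration is to be secured at the stage of 10 or 13.

## Steps

Step 1
Reactants: 1 (3,4-dimethoxyphenyl)acetaldehyde; 2 acrylonitrile (2.3 equiv)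
Product: 3 4-(3,4-dimethoxyphenyl)-4-formylheptanedinitrile
Conditions: Triton B (5 mol %), t-BuOH, 0 °C to rt
Reagents that add atoms: none
Why: Double Michael addition (cyanoethylation) of the acidic benzylic α-CH2 of an arylacetaldehyde, whose enolate is conjugated with the arene. The bis-adduct has no α-hydrogen and is the thermodynamic sink, and the new quaternary carbon is not stereogenic because both arms are identical.

Step 2
Reactants: 3 4-(3,4-dimethoxyphenyl)-4-formylheptanedinitrile
Product: 5 4-(3,4-dimethoxyphenyl)-4-(2-oxoethyl)heptanedinitrile, via enol ether 4 (not isolated)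
Conditions: Ph3P(CH2OMe)Cl, KOt-Bu, THF, 0 °C; then 2 M HCl, THF, rt
Reagents that add atoms: (methoxymethyl)triphenylphosphonium chloride, COC[P+](c1ccccc1)(c1ccccc1)c1ccccc1.[Cl-]; water, O
Why: Wittig methoxymethylenation of a non-enolisable aldehyde followed by acid hydrolysis of the enol ether, a standard one-carbon homologation that also works on α-quaternary aldehydes. The preformed ylide is not basic enough to deprotonate the CH2CN groups, and nitriles are inert to dilute acid at rt.

Step 3
Reactants: 5 4-(3,4-dimethoxyphenyl)-4-(2-oxoethyl)heptanedinitrile
Product: 6 4-(3,4-dimethoxyphenyl)-4-(prop-2-yn-1-yl)heptanedinitrile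
Conditions: Ohira–Bestmann reagent, K2CO3, MeOH, 0 °C to rt
Reagents that add atoms: dimethyl (1-diazo-2-oxopropyl)phosphonate, COP(=O)(OC)C(=[N+]=[N-])C(C)=O
Why: Seyferth–Gilbert homologation in the Ohira–Bestmann variant, in which the aldehyde carbon becomes C4a and the diazo carbon becomes C4. The carbonate/methanol medium is too weak to deprotonate the nitriles and tolerates enolisable aldehydes.

Step 4
Reactants: 6 4-(3,4-dimethoxyphenyl)-4-(prop-2-yn-1-yl)heptanedinitrile; 7 ethynyl(trimethyl)silane (4 equiv)
Product: 9 3-[(6R)-6-(3,4-dimethoxyphenyl)-5,6,7,8-tetrahydroquinolin-6-yl]propanenitrile, via 2-silylpyridine 8 (not isolated)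
Conditions: CoBr2 (10 mol %), chiral bis(oxazolinylphenyl)phosphine (N,P,N) ligand (12 mol %), Zn (30 mol %), ZnI2 (20 mol %), THF, 40 °C, slow addition of 6; then TBAF·3H2O, THF, rt
Reagents that add atoms: none
Why: Proposed new method: a cobalt(I)–chiral ligand complex binds the propargyl alkyne of 6 and the alkyne 7 and couples them oxidatively to a cobaltacyclopentadiene in which C4a and the silyl-bearing C2 are bound to cobalt; one of the two enantiotopic 2-cyanoethyl arms then coordinates through nitrogen and inserts into the Co–C4a bond (forming C4a–C8a), and reductive elimination closes N1–C2. The closest known reaction types are the CpCo-catalysed cocyclisation of ω-alkynenitriles with silylalkynes, which gives exactly the 5,6,7,8-tetrahydroquinoline ring system, and the Co-, Ni- and Rh-catalysed desymmetrising [2+2+2] pyridine syntheses of 2,2-disubstituted malononitriles; what is new is that the prochiral carbon lies γ to the nitrile carbons. The pyridine ring closes in the [2+2+2] mode (bonds C3–C4, C4a–C8a, N1–C2), and the carbocycle closes in the same event as a six-membered ring by intramolecular nitrile insertion over the four-atom tether C5–C6–C7–C8, helped by the geminal substitution at C6. C6 is the only new stereocentre and is set by the ligand-controlled choice between the two nitrile arms: it lies only two bonds from the cobalt-bound C4a and inside the ring that is forming, so the aryl group and the spectator arm must occupy the pseudo-equatorial and pseudo-axial sites of a chair-like transition state within the chiral pocket. Chemoselectivity for the mixed metallacycle is secured by the excess of 7, which is slow to homocouple, and by slow addition of 6, while the second nitrile can react only intermolecularly and should therefore remain. The silyl group takes the position α to cobalt for steric reasons and ends at C2, from which fluoride and water remove it readily through the stabilised 2-pyridyl anion, so that 7 serves as a liquid equivalent of the parent C2 alkyne.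

Step 5
Reactants: 9 3-[(6R)-6-(3,4-dimethoxyphenyl)-5,6,7,8-tetrahydroquinolin-6-yl]propanenitrile
Product: 10 3-[(6R)-6-(3,4-dimethoxyphenyl)-5,6,7,8-tetrahydroquinolin-6-yl]propanamide
Conditions: [PtH{(PMe2O)2H}(PMe2OH)] (2 mol %), EtOH/H2O, 80 °C
Reagents that add atoms: water, O
Why: Neutral platinum-catalysed nitrile hydration (Ghaffar–Parkins catalyst), which stops at the primary amide and leaves the aryl ethers and the pyridine untouched. C6 is quaternary and cannot epimerise.

Step 6
Reactants: 10 3-[(6R)-6-(3,4-dimethoxyphenyl)-5,6,7,8-tetrahydroquinolin-6-yl]propanamide
Product: 12 methyl N-{2-[(6S)-6-(3,4-dimethoxyphenyl)-5,6,7,8-tetrahydroquinolin-6-yl]ethyl}carbamate, via isocyanate 11 (not isolated)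
Conditions: PhI(OAc)2, MeOH, 0 °C to rt
Reagents that add atoms: methanol, CO
Why: Hofmann rearrangement with iodine(III): the N-iodanyl amide loses iodobenzene while Cβ migrates from carbon to nitrogen, and methanol traps the isocyanate. An iodine(III) reagent is chosen over a bromine-based one because the latter would brominate the veratryl ring; the descriptor changes from R to S only through the CIP ranking.

Step 7
Reactants: 12 methyl N-{2-[(6S)-6-(3,4-dimethoxyphenyl)-5,6,7,8-tetrahydroquinolin-6-yl]ethyl}carbamate
Product: 13 2-[(6S)-6-(3,4-dimethoxyphenyl)-5,6,7,8-tetrahydroquinolin-6-yl]-N-methylethan-1-amine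
Conditions: LiAlH4, THF, reflux; Fieser work-up
Reagents that add atoms: none
Why: Standard reduction of a carbamate to an N-methylamine, so that the former nitrile carbon ends as N–CH3. Aryl methyl ethers and the alkyl-substituted pyridine are normally inert to LiAlH4 in THF.

Step 8
Reactants: 13 2-[(6S)-6-(3,4-dimethoxyphenyl)-5,6,7,8-tetrahydroquinolin-6-yl]-N-methylethan-1-amine
Product: 14 N-{2-[(6S)-6-(3,4-dimethoxyphenyl)-5,6,7,8-tetrahydroquinolin-6-yl]ethyl}-N-methylformamide
Conditions: HCO2Et, reflux
Reagents that add atoms: ethyl formate, CCOC=O
Why: Aminolysis of a formate ester by the secondary amine; the pyridine nitrogen cannot be acylated irreversibly. The formamide is introduced last because it would not survive step 7.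

## Compound list

1 | (3,4-dimethoxyphenyl)acetaldehyde | COc1ccc(CC=O)cc1OC | starting material
2 | acrylonitrile | C=CC#N | starting material
3 | 4-(3,4-dimethoxyphenyl)-4-formylheptanedinitrile | COc1ccc(C(C=O)(CCC#N)CCC#N)cc1OC | intermediate
4 | 4-(3,4-dimethoxyphenyl)-4-(2-methoxyethenyl)heptanedinitrile (E/Z mixture, not isolated) | COC=CC(CCC#N)(CCC#N)c1ccc(OC)c(OC)c1 | intermediate
5 | 4-(3,4-dimethoxyphenyl)-4-(2-oxoethyl)heptanedinitrile | COc1ccc(C(CC=O)(CCC#N)CCC#N)cc1OC | intermediate
6 | 4-(3,4-dimethoxyphenyl)-4-(prop-2-yn-1-yl)heptanedinitrile | COc1ccc(C(CC#C)(CCC#N)CCC#N)cc1OC | intermediate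
7 | ethynyl(trimethyl)silane | C#C[Si](C)(C)C | starting material
8 | 3-[(6R)-6-(3,4-dimethoxyphenyl)-2-(trimethylsilyl)-5,6,7,8-tetrahydroquinolin-6-yl]propanenitrile (not isolated) | COc1ccc([C@@]2(CCC#N)CCc3nc([Si](C)(C)C)ccc3C2)cc1OC | intermediate
9 | 3-[(6R)-6-(3,4-dimethoxyphenyl)-5,6,7,8-tetrahydroquinolin-6-yl]propanenitrile | COc1ccc([C@@]2(CCC#N)CCc3ncccc3C2)cc1OC | intermediate
10 | 3-[(6R)-6-(3,4-dimethoxyphenyl)-5,6,7,8-tetrahydroquinolin-6-yl]propanamide | COc1ccc([C@@]2(CCC(N)=O)CCc3ncccc3C2)cc1OC | intermediate
11 | (6S)-6-(3,4-dimethoxyphenyl)-6-(2-isocyanatoethyl)-5,6,7,8-tetrahydroquinoline (not isolated) | COc1ccc([C@@]2(CCN=C=O)CCc3ncccc3C2)cc1OC | intermediate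
12 | methyl N-{2-[(6S)-6-(3,4-dimethoxyphenyl)-5,6,7,8-tetrahydroquinolin-6-yl]ethyl}carbamate | COc1ccc([C@@]2(CCNC(=O)OC)CCc3ncccc3C2)cc1OC | intermediate
13 | 2-[(6S)-6-(3,4-dimethoxyphenyl)-5,6,7,8-tetrahydroquinolin-6-yl]-N-methylethan-1-amine | COc1ccc([C@@]2(CCNC)CCc3ncccc3C2)cc1OC | intermediate
14 | N-{2-[(6S)-6-(3,4-dimethoxyphenyl)-5,6,7,8-tetrahydroquinolin-6-yl]ethyl}-N-methylformamide | COc1ccc([C@@]2(CCN(C)C=O)CCc3ncccc3C2)cc1OC | target

## Step count and least certain steps

Total step count: 8. Longest linear sequence: 8 (steps 1 to 8, from 1).

**Step 4 (key step, proposed new method).**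
- Most likely failure: insufficient discrimination between the two enantiotopic cyanoethyl arms, because the chiral pocket must read the difference between an aryl group and a flexible chain on a carbon that is not bound to the metal.
- Further problems could be cyclotrimerisation of the alkynes outrunning nitrile insertion, and inhibition of the catalyst by the product pyridine or by chelation of the dinitrile.
- Fallback (known chemistry), setting out from 6 and returning at 9: cocyclisation of 6 with 7 under CpCo(CO)2 catalysis (xylene, reflux, irradiation) gives the racemic 2-silylpyridine F1, and fluoride converts it into the racemic nitrile F2. F2 is resolved by crystallisation of its salts with an O,O′-diaroyltartaric acid at the basic N1, or by preparative chromatography on a chiral stationary phase, to give 9. The stereocentre then comes from a resolution and not from catalysis.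

**Step 1.**
- Most likely failure: self-condensation of the enolisable arylacetaldehyde and anionic polymerisation of the acceptor outrun the second, more hindered Michael addition.
- Fallback, setting out from 1 and returning at 3: condensation of 1 with pyrrolidine gives the conjugated enamine F3. F3 adds to 2 under neutral conditions (Stork enamine alkylation) to give the adduct enamine F4, and aqueous acid releases the mono-adduct aldehyde F5. F5 is α-branched and cannot undergo aldol dehydration, so it takes up the second equivalent of 2 under catalytic base to give 3.

**Step 6.**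
- Most likely failure: oxidation of the electron-rich veratryl ring by iodine(III), coordination of the reagent to the pyridine nitrogen that slows N-iodanylation, or capture of the isocyanate by unreacted amide.
- Fallback, setting out from 9 and returning at 12, which replaces steps 5 and 6 by a non-oxidative sequence: alkaline hydrolysis of 9 gives the carboxylic acid F6. Diphenylphosphoryl azide and triethylamine convert it into the acyl azide F7. On warming in toluene F7 undergoes Curtius rearrangement to 11, which methanol traps as 12.

**Step 7.**
- Most likely failure: the deprotonated N–H carbamate is a poor electrophile, so prolonged reflux is needed. During that time hydride addition to the pyridine ring may set in.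
- Fallback, setting out from 12 and returning at 14, in which the methyl group comes from alkylation and not from reduction: hydrolysis of 12 with KOH in aqueous ethylene glycol gives the primary amine F8, and ethyl formate gives the secondary formamide F9. Deprotonation with NaH followed by one equivalent of MeI at 0 °C gives 14. The formamide anion is far more nucleophilic than the pyridine nitrogen.

## Further compounds

F1 | step 4 | racemic 3-[6-(3,4-dimethoxyphenyl)-2-(trimethylsilyl)-5,6,7,8-tetrahydroquinolin-6-yl]propanenitrile | COc1ccc(C2(CCC#N)CCc3nc([Si](C)(C)C)ccc3C2)cc1OC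
F2 | step 4 | racemic 3-[6-(3,4-dimethoxyphenyl)-5,6,7,8-tetrahydroquinolin-6-yl]propanenitrile | COc1ccc(C2(CCC#N)CCc3ncccc3C2)cc1OC
F3 | step 1 | 1-[(E)-2-(3,4-dimethoxyphenyl)ethenyl]pyrrolidine | COc1ccc(/C=C/N2CCCC2)cc1OC
F4 | step 1 | 4-(3,4-dimethoxyphenyl)-5-(pyrrolidin-1-yl)pent-4-enenitrile | COc1ccc(C(CCC#N)=CN2CCCC2)cc1OC
F5 | step 1 | racemic 4-(3,4-dimethoxyphenyl)-5-oxopentanenitrile | COc1ccc(C(C=O)CCC#N)cc1OC
F6 | step 6 | 3-[(6R)-6-(3,4-dimethoxyphenyl)-5,6,7,8-tetrahydroquinolin-6-yl]propanoic acid | COc1ccc([C@@]2(CCC(=O)O)CCc3ncccc3C2)cc1OC
F7 | step 6 | 3-[(6R)-6-(3,4-dimethoxyphenyl)-5,6,7,8-tetrahydroquinolin-6-yl]propanoyl azide | COc1ccc([C@@]2(CCC(=O)N=[N+]=[N-])CCc3ncccc3C2)cc1OC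
F8 | step 7 | 2-[(6S)-6-(3,4-dimethoxyphenyl)-5,6,7,8-tetrahydroquinolin-6-yl]ethan-1-amine | COc1ccc([C@@]2(CCN)CCc3ncccc3C2)cc1OC
F9 | step 7 | N-{2-[(6S)-6-(3,4-dimethoxyphenyl)-5,6,7,8-tetrahydroquinolin-6-yl]ethyl}formamide | COc1ccc([C@@]2(CCNC=O)CCc3ncccc3C2)cc1OC
A1 | alternative 1 | N-{2-[(1S)-1-(3,4-dimethoxyphenyl)-4-oxocyclohex-2-en-1-yl]ethyl}-N-methylformamide | COc1ccc([C@@]2(CCN(C)C=O)C=CC(=O)CC2)cc1OC
A2 | alternative 1 | N-{2-[(6S)-6-(3,4-dimethoxyphenyl)-5,6-dihydroquinolin-6-yl]ethyl}-N-methylformamide | COc1ccc([C@@]2(CCN(C)C=O)C=Cc3ncccc3C2)cc1OC
A3 | alternative 2 | 7,8-dihydroquinolin-5(6H)-one | O=C1CCCc2ncccc21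
A4 | alternative 2 | racemic 6-(3,4-dimethoxyphenyl)-7,8-dihydroquinolin-5(6H)-one | COc1ccc(C2CCc3ncccc3C2=O)cc1OC
A5 | alternative 2 | [(6S)-6-(3,4-dimethoxyphenyl)-5-oxo-5,6,7,8-tetrahydroquinolin-6-yl]acetonitrile | COc1ccc([C@@]2(CC#N)CCc3ncccc3C2=O)cc1OC
A6 | alternative 3 | tert-butyl N-{2-[3-(3-bromopyridin-2-yl)-1-(3,4-dimethoxyphenyl)-3-hydroxycyclobutyl]ethyl}-N-methylcarbamate | COc1ccc(C2(CCN(C)C(=O)OC(C)(C)C)CC(O)(c3ncccc3Br)C2)cc1OC
A7 | alternative 3 | tert-butyl N-{2-[(6S)-6-(3,4-dimethoxyphenyl)-8-oxo-5,6,7,8-tetrahydroquinolin-6-yl]ethyl}-N-methylcarbamate | COc1ccc([C@@]2(CCN(C)C(=O)OC(C)(C)C)CC(=O)c3ncccc3C2)cc1OC
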